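**Assumption:** atoms carry germacrane numbers C1–C15. The target is read as (2S,3S,6R,7R,8R,10S) with a 4Z ring alkene and a Z (angelate) ester. This descriptor set was derived from the given SMILES and used to check every intermediate.

## Retrosynthetic overview

1. Target 16 comes from keto-aldehyde 15 by one cationic Prins / carbonyl-oxygen capture. This makes C1–C2 and C10–O3, so the ten-membered ring, the oxolane hemiketal and C2, C3 and C10 all arise in the last step.
2. Keto-aldehyde 15 comes from terminal enyne 14, where the alkyne is a latent C3(=O)–C2HO unit. The 4Z alkene is bought in starting material 5.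
3. Enyne 14 comes from anti-1,3-diol 11. Thermodynamic lactonisation selects O6 (trans-lactone, the first ring formed), and the remaining C8–OH takes the angelate.
4. Diol 11 comes from aldol 7 by Weinreb amide formation, methallyl Grignard addition (C9, C10, C14, C1) and Evans–Saksena reduction (C8).
5. Aldol 7 comes from itaconic anhydride (C7, C8, C11–C13), an Evans auxiliary and (Z)-enynal 6 (C2–C6, C15) by a deconjugative syn aldol that sets C6 and C7.

## Route

**Step 1**
- Reactants: 1, (S)-4-benzyl-1,3-oxazolidin-2-one; 2, itaconic anhydride
- Product: 3, 4-[(4S)-4-benzyl-2-oxo-oxazolidin-3-yl]-2-methylidene-4-oxobutanoic acid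
- Conditions: n-BuLi, THF, −78 °C; then 2, −78 → 0 °C; H3O+
- Reagents that add atoms: none beyond the numbered reactants
- Why: N-acylation by anhydride ring-opening, in which the lithium oxazolidinide attacks the non-conjugated, less hindered carbonyl (the same regiochemistry as alcoholysis or aminolysis of itaconic anhydride), so the exocyclic methylene is in place from the start and no stereocentre is formed.

**Step 2**
- Reactants: 3
- Product: 4, the tert-butyl ester of 3
- Conditions: Cl3CC(=NH)OtBu, BF3·OEt2 (cat.), CH2Cl2/cyclohexane, rt
- Reagents that add atoms: tert-butyl 2,2,2-trichloroacetimidate, CC(C)(C)OC(=N)C(Cl)(Cl)Cl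
- Why: Trichloroacetimidate esterification under near-neutral conditions masks C12 as an ester hindered enough to survive the AlMe3/amine and Grignard steps.

**Step 3**
- Reactants: 5, (Z)-3-methylpent-2-en-4-yn-1-ol
- Product: 6, (Z)-3-methylpent-2-en-4-ynal
- Conditions: MnO2, CH2Cl2, rt, dark; used as a solution
- Reagents that add atoms: none
- Why: MnO2 allylic oxidation is neutral, so the purchased Z geometry (the future 4Z alkene) is retained.

**Step 4**
- Reactants: 4; 6
- Product: 7, tert-butyl (3S,4R,5Z)-3-{[(4S)-4-benzyl-2-oxo-oxazolidin-3-yl]carbonyl}-4-hydroxy-6-methyl-2-methylideneoct-5-en-7-ynoate. This has 6R and the target geometry at C7 (the descriptor reads S here only because C8 is an acyl carbon).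
- Conditions: Bu2BOTf, Et3N, CH2Cl2, −78 → 0 °C; 6, −78 → 0 °C; pH 7 buffer, H2O2/MeOH, 0 °C
- Reagents that add atoms: none beyond the numbered reactants
- Why: Evans syn aldol in its deconjugative form for β,γ-unsaturated imides, where the Z(O)-boron dienolate reacts at the α-carbon through a Zimmerman–Traxler chair and the (S)-benzyl group blocks one face, giving the C6–O/C7–C11 syn pair (the future trans-lactone) in the required absolute sense.

**Step 5**
- Reactants: 7
- Product: 8, tert-butyl (3S,4R,5Z)-4-hydroxy-3-[methoxy(methyl)carbamoyl]-6-methyl-2-methylideneoct-5-en-7-ynoate (auxiliary 1 recovered)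
- Conditions: MeNH(OMe)·HCl, AlMe3, THF, −20 → 0 °C
- Reagents that add atoms: N,O-dimethylhydroxylamine hydrochloride, CNOC.Cl
- Why: AlMe3-mediated Weinreb transamination, accelerated by the β-aluminium alkoxide, takes place at the imide only and leaves C6, C7, the tert-butyl ester and the alkyne untouched.

**Step 6**
- Reactants: 8; 9, 2-methylallylmagnesium chloride
- Product: 10, tert-butyl (3S,4R,5Z)-4-hydroxy-6-methyl-3-(3-methylbut-3-enoyl)-2-methylideneoct-5-en-7-ynoate
- Conditions: 9 (4 equiv), THF, −78 → −40 °C; AcOH quench at −78 °C; used at once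
- Reagents that add atoms: 2-methylallylmagnesium chloride, C=C(C)C[Mg]Cl
- Why: Weinreb ketone synthesis, in which the chelated tetrahedral intermediate stops over-addition and keeps C7 non-enolisable until the cold acidic quench, with the extra equivalents consumed by the OH and the alkyne C–H.

**Step 7**
- Reactants: 10
- Product: 11, tert-butyl (3R,4R,5Z)-4-hydroxy-3-[(1R)-1-hydroxy-3-methylbut-3-en-1-yl]-6-methyl-2-methylideneoct-5-en-7-ynoate
- Conditions: Me4NBH(OAc)3, MeCN/AcOH 1:1, −30 °C
- Reagents that add atoms: none
- Why: Evans–Saksena hydroxyl-directed reduction, where the borohydride bound to O6 delivers hydride intramolecularly through a chair to give the 1,3-anti diol (8R), and the acrylate, alkenes and alkyne are inert.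

**Step 8**
- Reactants: 11
- Product: 12, (4R,5R)-4-[(1R)-1-hydroxy-3-methylbut-3-en-1-yl]-3-methylidene-5-[(1Z)-2-methylbut-1-en-3-yn-1-yl]oxolan-2-one
- Conditions: 85% aq H3PO4, toluene, rt
- Reagents that add atoms: none
- Why: Mild acid cleavage of the tert-butyl ester followed by lactonisation under equilibrating conditions favours the trans-β,γ-disubstituted 6,12-olide over the cis 8,12-olide, which differentiates the two hydroxyls without protecting groups, and the acid is too weak to protonate the methallyl alkene.

**Step 9**
- Reactants: 12; 13, angelic acid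
- Product: 14, (1R)-3-methyl-1-{(2R,3R)-4-methylidene-2-[(1Z)-2-methylbut-1-en-3-yn-1-yl]-5-oxooxolan-3-yl}but-3-en-1-yl (2Z)-2-methylbut-2-enoate
- Conditions: 13, 2,4,6-Cl3C6H2COCl, Et3N, toluene, rt; then 12, 75 °C (no DMAP)
- Reagents that add atoms: angelic acid, C/C=C(/C)C(=O)O
- Why: Yamaguchi mixed-anhydride esterification without a nucleophilic catalyst acylates the only free OH with retention at C8 and avoids angelate-to-tiglate isomerisation.

**Step 10**
- Reactants: 14
- Product: 15, (1R)-1-{(2R,3R)-2-[(1Z)-2-methyl-3,4-dioxobut-1-en-1-yl]-4-methylidene-5-oxooxolan-3-yl}-3-methylbut-3-en-1-yl (2Z)-2-methylbut-2-enoate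
- Conditions: IPrAuNTf2 (5 mol %), 3,5-dichloropyridine N-oxide (3 equiv), DCE, 40 °C; azeotropic drying; used crude
- Reagents that add atoms: 3,5-dichloropyridine N-oxide, [O-][n+]1cc(Cl)cc(Cl)c1 (two O atoms)
- Why: Gold-catalysed terminal-alkyne-to-glyoxal oxidation, where the N-oxide attacks the internal carbon C3 to give an α-oxo gold carbene at C2 that a second N-oxide oxidises faster than the remote alkene can reach it, and no acid or base is present to isomerise the Z-enone.

**Step 11**
- Reactants: 15
- Product: 16, 2β-hydroxy-1-desoxyniveusin A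
- Conditions: BF3·OEt2 (1.5 equiv), 4 Å MS, CH2Cl2 (0.5 mM, slow addition), −78 → −30 °C; then THF/H2O, NaHCO3
- Reagents that add atoms: water, O
- Why: Proposed new method: the BF3-activated aldehyde C2 (s-trans keto-aldehyde, monodentate Lewis acid) is attacked by the CH2 terminus C1 of the 1,1-disubstituted alkene; the resulting tertiary C10 cation is captured through a five-membered array by the C3 ketone oxygen, and the allyl-stabilised oxocarbenium ion takes up water on quench to give the hemiketal. C3 is fixed because only a cis-2,5-bridged oxolane can span the ring. C10–O forms anti to the C8 acyloxy group, whose carbonyl shields (or reversibly caps) its own face, giving the 8,10-anti relationship. The bulky BF3-bound O2 takes the oxolane face away from both methyl groups C14 and C15, giving 2β-OH trans to 3-OH. Any ene by-products re-enter the same cation on protonation. Closest known reaction types are Prins macrocyclisations, Lewis-acid macrocyclic ene reactions of activated aldehydes, and glyoxylate-ene reactions of 1,1-disubstituted alkenes.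

## Compound list

| No. | Name | SMILES | Role |
|---|---|---|---|
| 1 | (S)-4-benzyl-1,3-oxazolidin-2-one | `O=C1N[C@@H](Cc2ccccc2)CO1` | starting material |
| 2 | itaconic anhydride | `C=C1CC(=O)OC1=O` | starting material |
| 3 | imide acid | `C=C(CC(=O)N1[C@@H](Cc2ccccc2)COC1=O)C(=O)O` | intermediate |
| 4 | imide tert-butyl ester | `C=C(CC(=O)N1[C@@H](Cc2ccccc2)COC1=O)C(=O)OC(C)(C)C` | intermediate |
| 5 | (Z)-3-methylpent-2-en-4-yn-1-ol | `C#C/C(C)=C\CO` | starting material |
| 6 | (Z)-3-methylpent-2-en-4-ynal | `C#C/C(C)=C\C=O` | intermediate |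
| 7 | syn-aldol imide | `CC(C)(C)OC(=O)C(=C)[C@H](C(=O)N1[C@@H](Cc2ccccc2)COC1=O)[C@H](O)/C=C(/C)C#C` | intermediate |
| 8 | Weinreb amide | `CC(C)(C)OC(=O)C(=C)[C@H](C(=O)N(C)OC)[C@H](O)/C=C(/C)C#C` | intermediate |
| 9 | 2-methylallylmagnesium chloride | `C=C(C)C[Mg]Cl` | starting material |
| 10 | β-hydroxy methallyl ketone | `CC(C)(C)OC(=O)C(=C)[C@H](C(=O)CC(C)=C)[C@H](O)/C=C(/C)C#C` | intermediate |
| 11 | anti-1,3-diol | `CC(C)(C)OC(=O)C(=C)[C@H]([C@H](O)CC(C)=C)[C@H](O)/C=C(/C)C#C` | intermediate |
| 12 | trans-α-methylene lactone alcohol | `C=C1C(=O)O[C@H](/C=C(/C)C#C)[C@H]1[C@H](O)CC(C)=C` | intermediate |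
| 13 | angelic acid | `C/C=C(/C)C(=O)O` | starting material |
| 14 | enyne angelate | `C=C1C(=O)O[C@H](/C=C(/C)C#C)[C@H]1[C@H](OC(=O)/C(C)=C\C)CC(C)=C` | intermediate |
| 15 | (Z)-vinyl keto-aldehyde | `C=C1C(=O)O[C@H](/C=C(/C)C(=O)C=O)[C@H]1[C@H](OC(=O)/C(C)=C\C)CC(C)=C` | intermediate |
| 16 | 2β-hydroxy-1-desoxyniveusin A | `C=C1C(=O)O[C@@H]2/C=C(/C)[C@]3(O)O[C@](C)(C[C@@H](OC(=O)/C(C)=C\C)[C@@H]12)C[C@@H]3O` | target |

## Step count

- Total steps: 11
- Longest linear sequence: 10 (steps 1, 2, 4–11)

## Three steps most likely to fail

1. **Step 11.** The risks are the ten-membered cationic closure itself, the facial selectivity at C2 and C10, and a 1,2-hydride (α-ketol) shift in the oxocarbenium ion.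
   - Fallback: switch from a cationic to a pericyclic closure. Convert 15 to the α-keto aldoxime and then the acyl nitrile oxide. An intramolecular [3+2] cycloaddition to the 1,1-disubstituted alkene makes C1–C2 and C10–O concertedly with intrinsic regiochemistry. Mo(CO)6 cleavage of the N–O bond gives the 2-oxo-3,10-hemiketal, and a 3-OH-directed Me4NBH(OAc)3 reduction then sets 2β-OH separately.
2. **Step 10.** The risk is forming and handling the Z-vinyl glyoxal, or interception of the gold carbene.
3. **Step 6.** The risks are Grignard chemoselectivity against the acrylate ester and the lability of β,γ-enone 10.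
   - Fallback: remove the ketone from the plan. Run a Crimmins thiazolidinethione syn aldol on the methyl ester analogue and reduce with DIBAL directly to the β-hydroxy aldehyde. Then carry out indium-mediated methallylation in water under chelation control, which gives the 1,3-anti diol that lactonises with catalytic PPTS.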